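**Retrosynthetic overview**
1. The angelate goes on C8 last-but-one by Mitsunobu inversion; before that, allylic oxidation gives the C1 ketone.
2. Ring A (oxepene) is closed by ring-closing metathesis at C2=C3; ring B (oxepane) is closed just before by 7-exo opening of a C1–C10 vinyl epoxide by the C5 hydroxyl, with inversion at C10.
3. Key late union (C7–C8): zinc Barbier allylation of epoxy aldehyde fragment E (C8–C10, C14, C1, C2) with α-(bromomethyl)butenolide fragment W (C3–C7, C11–C13, C15), which already holds ring C.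
4. Fragment W: Sharpless epoxide of a butenediol monoether, vinyl cuprate opening, then Nozaki–Hiyama–Kishi coupling/lactonisation with a (Z)-β-iodoacrylate. Fragment E: butynol, carboalumination, Sharpless epoxidation, Wittig.
5. Ring order: C (in fragment W), then B, then A.

Locants used below (germacrane style): C1 ketone carbon, C2=C3 ring olefin, C4 (carries C15H2OH), C5 (ether CH), C6 (lactone O–CH), C7, C8 (ester CH), C9 (CH2), C10 (ether carbon carrying C14H3), C11=C13 (exocyclic methylene), C12 (lactone C=O).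

Assumption: the SMILES is taken literally; its (5R,10S) pairing puts the C4 and C1 arms trans across the ether oxygen (an inside–outside 11-oxabicyclo[4.4.1]undecenone), and every intermediate is drawn to deliver exactly the descriptors 4R,5R,6S,7R,8R,10S.

**Step 1**
Reactants: 1 (E)-but-2-ene-1,4-diol
Product: 2 (E)-4-[(4-methoxybenzyl)oxy]but-2-en-1-ol
Conditions: NaH, PMBCl, n-Bu4NI (cat.), THF/DMF, 0 °C → rt (3 equiv of 1)
Reagents that add atoms: 4-methoxybenzyl chloride, COc1ccc(CCl)cc1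
Why: Williamson etherification of the mono-alkoxide of the symmetrical diol (used in excess) gives the mono-PMB ether and leaves one allylic alcohol free to direct the epoxidation; no stereocentre is formed.

**Step 2**
Reactants: 2 (E)-4-[(4-methoxybenzyl)oxy]but-2-en-1-ol
Product: 3 [(2S,3S)-3-{[(4-methoxybenzyl)oxy]methyl}oxiran-2-yl]methanol
Conditions: Ti(OiPr)4 (10 mol %), L-(+)-diisopropyl tartrate (12 mol %), t-BuOOH, 4 Å MS, CH2Cl2, −20 °C
Reagents that add atoms: tert-butyl hydroperoxide, CC(C)(C)OO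
Why: Sharpless asymmetric epoxidation of the (E)-allylic alcohol, in which the L-(+)-tartrate–titanium complex delivers oxygen to one alkene face to give the (2S,3S)-trans-epoxide, setting the future C5 (kept) and C4 (to be inverted).

**Step 3**
Reactants: 3 [(2S,3S)-3-{[(4-methoxybenzyl)oxy]methyl}oxiran-2-yl]methanol
Product: 4 (2R,3R)-4-[(4-methoxybenzyl)oxy]-2-vinylbutane-1,3-diol
Conditions: CH2=CHMgBr (3 equiv), CuI (10 mol %), THF, −40 → −10 °C
Reagents that add atoms: vinylmagnesium bromide, C=C[Mg]Br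
Why: Copper-catalysed Grignard opening of the 2,3-epoxy alcohol is an SN2 attack at C2, the carbon next to the magnesium alkoxide, so vinyl enters with inversion and gives the 2-vinyl-1,3-diol with C4 R and C5 R; the minor 1,2-diol regioisomer is removed by chromatography.

**Step 4**
Reactants: 4 (2R,3R)-4-[(4-methoxybenzyl)oxy]-2-vinylbutane-1,3-diol
Product: 6 tert-butyl{[(2R,3R)-4-[(4-methoxybenzyl)oxy]-3-[(triethylsilyl)oxy]-2-vinylbutyl]oxy}diphenylsilane, via mono-TBDPS ether 5 (not isolated)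
Conditions: TBDPSCl (1.05 equiv), imidazole, CH2Cl2, 0 °C; then TESCl, DMAP (cat.), rt
Reagents that add atoms: tert-butyl(chloro)diphenylsilane, CC(C)(C)[Si](Cl)(c1ccccc1)c1ccccc1; chlorotriethylsilane, CC[Si](Cl)(CC)CC
Why: Silyl ether formation in one flask: the bulky TBDPSCl takes only the primary alcohol (C15) and TESCl then caps the secondary C5 alcohol as an acid-labile ether, with no change at the stereocentres.

**Step 5**
Reactants: 6 tert-butyl{[(2R,3R)-4-[(4-methoxybenzyl)oxy]-3-[(triethylsilyl)oxy]-2-vinylbutyl]oxy}diphenylsilane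
Product: 7 (2R,3R)-3-{[(tert-butyldiphenylsilyl)oxy]methyl}-2-[(triethylsilyl)oxy]pent-4-en-1-ol
Conditions: DDQ, CH2Cl2/pH 7 phosphate buffer, 0 °C
Reagents that add atoms: none
Why: Oxidative cleavage of the PMB ether by DDQ (hydride abstraction from the electron-rich benzylic position, then hydrolysis) frees the C6 alcohol while the silyl ethers and the vinyl group are untouched under buffering.

**Step 6**
Reactants: 7 (2R,3R)-3-{[(tert-butyldiphenylsilyl)oxy]methyl}-2-[(triethylsilyl)oxy]pent-4-en-1-ol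
Product: 8 (2R,3R)-3-{[(tert-butyldiphenylsilyl)oxy]methyl}-2-[(triethylsilyl)oxy]pent-4-enal
Conditions: Dess–Martin periodinane, NaHCO3, CH2Cl2, 0 °C → rt
Reagents that add atoms: none
Why: Dess–Martin oxidation gives the α-silyloxy aldehyde under buffered, non-basic conditions that do not epimerise C5, and the aldehyde is used at once.

**Step 7**
Reactants: 9 methyl prop-2-ynoate
Product: 10 methyl (Z)-2-(hydroxymethyl)-3-iodoprop-2-enoate
Conditions: n-Bu4NI, TiCl4, 1,3,5-trioxane, CH2Cl2, −78 → 0 °C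
Reagents that add atoms: tetrabutylammonium iodide, CCCC[N+](CCCC)(CCCC)CCCC.[I-]; 1,3,5-trioxane, C1OCOCO1
Why: Conjugate addition of iodide to the TiCl4-activated ynoate gives a titanium allenolate that is trapped by formaldehyde (β-iodo Morita–Baylis–Hillman-type aldol), and at low temperature the kinetic (Z)-isomer with iodine cis to the ester is formed.

**Step 8**
Reactants: 8 (2R,3R)-3-{[(tert-butyldiphenylsilyl)oxy]methyl}-2-[(triethylsilyl)oxy]pent-4-enal; 10 methyl (Z)-2-(hydroxymethyl)-3-iodoprop-2-enoate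
Product: 12 (5S)-5-[(1R,2R)-2-{[(tert-butyldiphenylsilyl)oxy]methyl}-1-[(triethylsilyl)oxy]but-3-en-1-yl]-3-(hydroxymethyl)furan-2(5H)-one, via hydroxy ester 11 (not isolated)
Conditions: CrCl2 (4 equiv), NiCl2 (2 mol %), DMF, rt; then PPTS (cat.), CH2Cl2, rt
Reagents that add atoms: none
Why: Nozaki–Hiyama–Kishi coupling, in which the alkenylchromium species from 10 keeps its (Z)-geometry and adds only to the aldehyde from the Felkin–Anh face (C5–OTES anti to the nucleophile) to set C6 as S (5,6-anti), after which the ester, cis to the new carbinol, lactonises to the butenolide of ring C.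

**Step 9**
Reactants: 12 (5S)-5-[(1R,2R)-2-{[(tert-butyldiphenylsilyl)oxy]methyl}-1-[(triethylsilyl)oxy]but-3-en-1-yl]-3-(hydroxymethyl)furan-2(5H)-one
Product: 13 (5S)-3-(bromomethyl)-5-[(1R,2R)-2-{[(tert-butyldiphenylsilyl)oxy]methyl}-1-[(triethylsilyl)oxy]but-3-en-1-yl]furan-2(5H)-one (fragment W)
Conditions: CBr4, PPh3, 2,6-lutidine, CH2Cl2, −20 → 0 °C
Reagents that add atoms: carbon tetrabromide, BrC(Br)(Br)Br
Why: Appel bromination, an SN2 displacement of the alkoxyphosphonium ion by bromide at the primary allylic carbon, gives the allylic bromide under buffered conditions that neither cleave the TES ether nor enolise C6.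

**Step 10**
Reactants: 14 but-3-yn-1-ol
Product: 15 (but-3-yn-1-yloxy)(tert-butyl)dimethylsilane
Conditions: TBSCl, imidazole, CH2Cl2, rt
Reagents that add atoms: tert-butyl(chloro)dimethylsilane, CC(C)(C)[Si](C)(C)Cl
Why: Silyl ether formation protects the primary alcohol so that it survives the organoaluminium step.

**Step 11**
Reactants: 15 (but-3-yn-1-yloxy)(tert-butyl)dimethylsilane
Product: 17 (E)-5-{[tert-butyl(dimethyl)silyl]oxy}-3-methylpent-2-en-1-ol, via alkenylalane 16 (not isolated)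
Conditions: Me3Al, Cp2ZrCl2 (25 mol %), CH2Cl2, 0 °C → rt; then n-BuLi, (CH2O)n, THF, −30 °C → rt
Reagents that add atoms: trimethylaluminium, C[Al](C)C; paraformaldehyde (as formaldehyde), C=O
Why: Negishi zirconium-catalysed carboalumination adds methyl and aluminium syn across the terminal alkyne (methyl on the internal carbon) and the derived alanate is hydroxymethylated with retention, so only the (E)-trisubstituted allylic alcohol is formed.

**Step 12**
Reactants: 17 (E)-5-{[tert-butyl(dimethyl)silyl]oxy}-3-methylpent-2-en-1-ol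
Product: 18 [(2R,3R)-3-(2-{[tert-butyl(dimethyl)silyl]oxy}ethyl)-3-methyloxiran-2-yl]methanol
Conditions: Ti(OiPr)4 (10 mol %), D-(−)-diisopropyl tartrate (12 mol %), t-BuOOH, 4 Å MS, CH2Cl2, −20 °C
Reagents that add atoms: tert-butyl hydroperoxide, CC(C)(C)OO
Why: Sharpless asymmetric epoxidation of the geraniol-type (E)-allylic alcohol with the D-(−)-tartrate gives the (2R,3R)-epoxide, whose quaternary carbon is the future C10 and is set here so that inversion in step 18 gives 10S.

**Step 13**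
Reactants: 18 [(2R,3R)-3-(2-{[tert-butyl(dimethyl)silyl]oxy}ethyl)-3-methyloxiran-2-yl]methanol
Product: 19 (2S,3R)-3-(2-{[tert-butyl(dimethyl)silyl]oxy}ethyl)-3-methyloxirane-2-carbaldehyde
Conditions: Dess–Martin periodinane, NaHCO3, CH2Cl2, 0 °C
Reagents that add atoms: none
Why: Dess–Martin oxidation converts the epoxy alcohol into the α,β-epoxy aldehyde without opening the epoxide or epimerising the α-carbon.

**Step 14**
Reactants: 19 (2S,3R)-3-(2-{[tert-butyl(dimethyl)silyl]oxy}ethyl)-3-methyloxirane-2-carbaldehyde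
Product: 20 tert-butyldimethyl{2-[(2R,3R)-2-methyl-3-vinyloxiran-2-yl]ethoxy}silane
Conditions: Ph3PCH3Br, KN(SiMe3)2, THF, −78 → 0 °C
Reagents that add atoms: methyltriphenylphosphonium bromide, C[P+](c1ccccc1)(c1ccccc1)c1ccccc1.[Br-]
Why: Wittig methylenation with the non-stabilised ylide at low temperature turns the aldehyde into the vinyl group (future C2 and the CH2 lost in step 19) without touching the epoxide stereocentres.

**Step 15**
Reactants: 20 tert-butyldimethyl{2-[(2R,3R)-2-methyl-3-vinyloxiran-2-yl]ethoxy}silane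
Product: 21 2-[(2R,3R)-2-methyl-3-vinyloxiran-2-yl]ethan-1-ol
Conditions: Bu4NF, THF, 0 °C
Reagents that add atoms: none
Why: Fluoride-mediated desilylation frees the primary alcohol under basic conditions in which the hydroxy epoxide does not cyclise.

**Step 16**
Reactants: 21 2-[(2R,3R)-2-methyl-3-vinyloxiran-2-yl]ethan-1-ol
Product: 22 2-[(2R,3R)-2-methyl-3-vinyloxiran-2-yl]acetaldehyde (fragment E)
Conditions: Dess–Martin periodinane, NaHCO3, CH2Cl2, 0 °C (used crude)
Reagents that add atoms: none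
Why: Dess–Martin oxidation under bicarbonate buffer gives the β,γ-epoxy aldehyde without the base that would cause β-elimination of the epoxide, and the crude aldehyde is coupled directly.

**Step 17**
Reactants: 13 (5S)-3-(bromomethyl)-5-[(1R,2R)-2-{[(tert-butyldiphenylsilyl)oxy]methyl}-1-[(triethylsilyl)oxy]but-3-en-1-yl]furan-2(5H)-one; 22 2-[(2R,3R)-2-methyl-3-vinyloxiran-2-yl]acetaldehyde
Product: 24 (4R,5S)-5-[(1R,2R)-2-{[(tert-butyldiphenylsilyl)oxy]methyl}-1-[(triethylsilyl)oxy]but-3-en-1-yl]-4-{(1S)-1-hydroxy-2-[(2R,3R)-2-methyl-3-vinyloxiran-2-yl]ethyl}-3-methylideneoxolan-2-one, via allylzinc bromide 23 (not isolated)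
Conditions: Zn dust, THF/sat. aq NH4Cl, 0 °C
Reagents that add atoms: none
Why: Zinc Barbier allylation through a six-membered chair transition state: the allylzinc attacks with its γ-carbon (C7) on the butenolide face opposite the C6 side chain, giving the 6,7-trans α-methylene lactone (7R), and the ring-locked allyl geometry with an equatorial aldehyde residue gives the 7,8-anti alcohol (8S, the C8 epimer of the target, corrected in step 21), while the buffered aqueous medium protonates the alkoxide before it can translactonise or attack the epoxide.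

**Step 18**
Reactants: 24 (4R,5S)-5-[(1R,2R)-2-{[(tert-butyldiphenylsilyl)oxy]methyl}-1-[(triethylsilyl)oxy]but-3-en-1-yl]-4-{(1S)-1-hydroxy-2-[(2R,3R)-2-methyl-3-vinyloxiran-2-yl]ethyl}-3-methylideneoxolan-2-one
Product: 26 oxepane-fused α-methylene lactone (rings B and C; 1R,4R,5R,6S,7R,8S,10S) with 1-OH, 8-OH and 15-OTBDPS, via C5 alcohol 25 (not isolated)
Conditions: CSA (20 mol %), wet CH2Cl2, 0 °C → rt
Reagents that add atoms: none
Why: Acid removes the TES group and activates the trisubstituted vinyl epoxide, and the 7-exo epoxide-opening etherification by the C5 hydroxyl at the tertiary carbon C10 proceeds with inversion (10R to 10S) to close ring B, leaving the epoxide oxygen as the C1 allylic alcohol and placing the C1 and C4 arms trans across the ether oxygen.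

**Step 19**
Reactants: 26 oxepane-fused α-methylene lactone (1R,4R,5R,6S,7R,8S,10S) with 1-OH, 8-OH and 15-OTBDPS
Product: 27 (1R,4R,5R,6S,7R,8S,10S)-15-[(tert-butyldiphenylsilyl)oxy]-5,10-epoxy-1,8-dihydroxygermacra-2(Z),11(13)-dien-12,6-olide
Conditions: second-generation Hoveyda–Grubbs catalyst [RuCl2(H2IMes)(=CH-C6H4-2-OiPr)] (15 mol %), 1,4-benzoquinone (30 mol %), toluene (1 mM), 80 °C
Reagents that add atoms: none
Why: Ring-closing metathesis of the two terminal vinyl groups gives the cis-cycloheptene of ring A with loss of ethene, which makes the closure of the strained inside–outside bicycle irreversible at high dilution, while the electron-poor 1,1-disubstituted methylene lactone does not take part and benzoquinone suppresses isomerisation of the allylic alcohol.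

**Step 20**
Reactants: 27 (1R,4R,5R,6S,7R,8S,10S)-15-[(tert-butyldiphenylsilyl)oxy]-5,10-epoxy-1,8-dihydroxygermacra-2(Z),11(13)-dien-12,6-olide
Product: 28 (4R,5R,6S,7R,8S,10S)-15-[(tert-butyldiphenylsilyl)oxy]-5,10-epoxy-8-hydroxy-1-oxogermacra-2(Z),11(13)-dien-12,6-olide
Conditions: MnO2 (excess), CH2Cl2, rt
Reagents that add atoms: none
Why: MnO2 oxidises only the allylic C1 alcohol to the enone (allylic alcohol oxidation) and leaves the saturated C8 alcohol free for the next step.

**Step 21**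
Reactants: 28 (4R,5R,6S,7R,8S,10S)-15-[(tert-butyldiphenylsilyl)oxy]-5,10-epoxy-8-hydroxy-1-oxogermacra-2(Z),11(13)-dien-12,6-olide; 29 angelic acid, (Z)-2-methylbut-2-enoic acid
Product: 30 (4R,5R,6S,7R,8R,10S)-8-angeloyloxy-15-[(tert-butyldiphenylsilyl)oxy]-5,10-epoxy-1-oxogermacra-2(Z),11(13)-dien-12,6-olide
Conditions: PPh3, DIAD, toluene, 0 °C → rt
Reagents that add atoms: none
Why: Mitsunobu esterification: the C8 alcohol is activated as its alkoxyphosphonium ion and displaced by angelate in an SN2 step, so the 8S alcohol becomes the 8R ester with inversion, under neutral conditions that keep the (Z)-geometry of the acid.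

**Step 22**
Reactants: 30 (4R,5R,6S,7R,8R,10S)-8-angeloyloxy-15-[(tert-butyldiphenylsilyl)oxy]-5,10-epoxy-1-oxogermacra-2(Z),11(13)-dien-12,6-olide
Product: 31 (4R,5R,6S,7R,8R,10S)-8-angeloyloxy-5,10-epoxy-15-hydroxy-1-oxogermacra-2(Z),11(13)-dien-12,6-olide (CNP0274187.1)
Conditions: HF·pyridine, pyridine, THF, 0 °C → rt
Reagents that add atoms: none
Why: Fluoride-mediated desilylation under buffered acidic conditions removes the primary TBDPS ether without the base that could isomerise the angelate or eliminate the C5 ether through the enone, giving the target.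

**Compound list**
1 | (E)-but-2-ene-1,4-diol | OC/C=C/CO | starting material
2 | (E)-4-[(4-methoxybenzyl)oxy]but-2-en-1-ol | OC/C=C/COCc1ccc(OC)cc1 | intermediate
3 | [(2S,3S)-3-{[(4-methoxybenzyl)oxy]methyl}oxiran-2-yl]methanol | OC[C@@H]1O[C@H]1COCc1ccc(OC)cc1 | intermediate
4 | (2R,3R)-4-[(4-methoxybenzyl)oxy]-2-vinylbutane-1,3-diol | COc1ccc(COC[C@H](O)[C@@H](CO)C=C)cc1 | intermediate
5 | (2R,3R)-3-{[(tert-butyldiphenylsilyl)oxy]methyl}-1-[(4-methoxybenzyl)oxy]pent-4-en-2-ol (not isolated) | COc1ccc(COC[C@H](O)[C@@H](CO[Si](c2ccccc2)(c2ccccc2)C(C)(C)C)C=C)cc1 | intermediate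
6 | tert-butyl{[(2R,3R)-4-[(4-methoxybenzyl)oxy]-3-[(triethylsilyl)oxy]-2-vinylbutyl]oxy}diphenylsilane | COc1ccc(COC[C@H](O[Si](CC)(CC)CC)[C@@H](CO[Si](c2ccccc2)(c2ccccc2)C(C)(C)C)C=C)cc1 | intermediate
7 | (2R,3R)-3-{[(tert-butyldiphenylsilyl)oxy]methyl}-2-[(triethylsilyl)oxy]pent-4-en-1-ol | OC[C@H](O[Si](CC)(CC)CC)[C@@H](CO[Si](c1ccccc1)(c1ccccc1)C(C)(C)C)C=C | intermediate
8 | (2R,3R)-3-{[(tert-butyldiphenylsilyl)oxy]methyl}-2-[(triethylsilyl)oxy]pent-4-enal | O=C[C@H](O[Si](CC)(CC)CC)[C@@H](CO[Si](c1ccccc1)(c1ccccc1)C(C)(C)C)C=C | intermediate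
9 | methyl prop-2-ynoate (methyl propiolate) | C#CC(=O)OC | starting material
10 | methyl (Z)-2-(hydroxymethyl)-3-iodoprop-2-enoate | COC(=O)/C(CO)=C\I | intermediate
11 | methyl (2Z,4S,5R,6R)-6-{[(tert-butyldiphenylsilyl)oxy]methyl}-4-hydroxy-2-(hydroxymethyl)-5-[(triethylsilyl)oxy]octa-2,7-dienoate (not isolated) | COC(=O)/C(CO)=C\[C@H](O)[C@H](O[Si](CC)(CC)CC)[C@@H](CO[Si](c1ccccc1)(c1ccccc1)C(C)(C)C)C=C | intermediate
12 | (5S)-5-[(1R,2R)-2-{[(tert-butyldiphenylsilyl)oxy]methyl}-1-[(triethylsilyl)oxy]but-3-en-1-yl]-3-(hydroxymethyl)furan-2(5H)-one | OCC1=C[C@H](OC1=O)[C@H](O[Si](CC)(CC)CC)[C@@H](CO[Si](c2ccccc2)(c2ccccc2)C(C)(C)C)C=C | intermediate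
13 | (5S)-3-(bromomethyl)-5-[(1R,2R)-2-{[(tert-butyldiphenylsilyl)oxy]methyl}-1-[(triethylsilyl)oxy]but-3-en-1-yl]furan-2(5H)-one (fragment W) | BrCC1=C[C@H](OC1=O)[C@H](O[Si](CC)(CC)CC)[C@@H](CO[Si](c2ccccc2)(c2ccccc2)C(C)(C)C)C=C | intermediate
14 | but-3-yn-1-ol | C#CCCO | starting material
15 | (but-3-yn-1-yloxy)(tert-butyl)dimethylsilane | C#CCCO[Si](C)(C)C(C)(C)C | intermediate
16 | [(E)-4-{[tert-butyl(dimethyl)silyl]oxy}-2-methylbut-1-en-1-yl]dimethylalane (not isolated) | C[Al](C)/C=C(\C)CCO[Si](C)(C)C(C)(C)C | intermediate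
17 | (E)-5-{[tert-butyl(dimethyl)silyl]oxy}-3-methylpent-2-en-1-ol | OC/C=C(\C)CCO[Si](C)(C)C(C)(C)C | intermediate
18 | [(2R,3R)-3-(2-{[tert-butyl(dimethyl)silyl]oxy}ethyl)-3-methyloxiran-2-yl]methanol | OC[C@H]1O[C@]1(C)CCO[Si](C)(C)C(C)(C)C | intermediate
19 | (2S,3R)-3-(2-{[tert-butyl(dimethyl)silyl]oxy}ethyl)-3-methyloxirane-2-carbaldehyde | O=C[C@H]1O[C@]1(C)CCO[Si](C)(C)C(C)(C)C | intermediate
20 | tert-butyldimethyl{2-[(2R,3R)-2-methyl-3-vinyloxiran-2-yl]ethoxy}silane | C=C[C@H]1O[C@]1(C)CCO[Si](C)(C)C(C)(C)C | intermediate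
21 | 2-[(2R,3R)-2-methyl-3-vinyloxiran-2-yl]ethan-1-ol | C=C[C@H]1O[C@]1(C)CCO | intermediate
22 | 2-[(2R,3R)-2-methyl-3-vinyloxiran-2-yl]acetaldehyde (fragment E) | C=C[C@H]1O[C@]1(C)CC=O | intermediate
23 | allylzinc bromide from 13, bromo{[(5S)-5-(silyloxy side chain)-2-oxo-2,5-dihydrofuran-3-yl]methyl}zinc (not isolated) | Br[Zn]CC1=C[C@H](OC1=O)[C@H](O[Si](CC)(CC)CC)[C@@H](CO[Si](c2ccccc2)(c2ccccc2)C(C)(C)C)C=C | intermediate
24 | (4R,5S)-5-[(1R,2R)-2-{[(tert-butyldiphenylsilyl)oxy]methyl}-1-[(triethylsilyl)oxy]but-3-en-1-yl]-4-{(1S)-1-hydroxy-2-[(2R,3R)-2-methyl-3-vinyloxiran-2-yl]ethyl}-3-methylideneoxolan-2-one | C=C1C(=O)O[C@H]([C@H](O[Si](CC)(CC)CC)[C@@H](CO[Si](c2ccccc2)(c2ccccc2)C(C)(C)C)C=C)[C@H]1[C@@H](O)C[C@@]1(C)O[C@@H]1C=C | intermediate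
25 | (4R,5S)-5-[(1R,2R)-2-{[(tert-butyldiphenylsilyl)oxy]methyl}-1-hydroxybut-3-en-1-yl]-4-{(1S)-1-hydroxy-2-[(2R,3R)-2-methyl-3-vinyloxiran-2-yl]ethyl}-3-methylideneoxolan-2-one (not isolated) | C=C1C(=O)O[C@H]([C@H](O)[C@@H](CO[Si](c2ccccc2)(c2ccccc2)C(C)(C)C)C=C)[C@H]1[C@@H](O)C[C@@]1(C)O[C@@H]1C=C | intermediate
26 | oxepane-fused α-methylene-γ-lactone (rings B and C; 1R,4R,5R,6S,7R,8S,10S): 5,10-ether, 8-OH, C10 carrying CH3 and the (R)-1-hydroxyprop-2-enyl group, C5 carrying the (R)-1-[(tert-butyldiphenylsilyl)oxy]but-3-en-2-yl group | C=C1C(=O)O[C@@H]2[C@H](O[C@@](C)(C[C@H](O)[C@@H]12)[C@H](O)C=C)[C@@H](CO[Si](c3ccccc3)(c3ccccc3)C(C)(C)C)C=C | intermediate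
27 | (1R,4R,5R,6S,7R,8S,10S)-15-[(tert-butyldiphenylsilyl)oxy]-5,10-epoxy-1,8-dihydroxygermacra-2(Z),11(13)-dien-12,6-olide | C=C1C(=O)O[C@@H]2[C@@H]3O[C@@](C)(C[C@H](O)[C@@H]12)[C@H](O)C=C[C@@H]3CO[Si](c4ccccc4)(c4ccccc4)C(C)(C)C | intermediate
28 | (4R,5R,6S,7R,8S,10S)-15-[(tert-butyldiphenylsilyl)oxy]-5,10-epoxy-8-hydroxy-1-oxogermacra-2(Z),11(13)-dien-12,6-olide | C=C1C(=O)O[C@@H]2[C@@H]3O[C@@](C)(C[C@H](O)[C@@H]12)C(=O)C=C[C@@H]3CO[Si](c4ccccc4)(c4ccccc4)C(C)(C)C | intermediate
29 | angelic acid, (Z)-2-methylbut-2-enoic acid | C/C=C(/C)C(=O)O | starting material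
30 | (4R,5R,6S,7R,8R,10S)-8-angeloyloxy-15-[(tert-butyldiphenylsilyl)oxy]-5,10-epoxy-1-oxogermacra-2(Z),11(13)-dien-12,6-olide | C=C1C(=O)O[C@@H]2[C@@H]3O[C@@](C)(C[C@@H](OC(=O)/C(C)=C\C)[C@@H]12)C(=O)C=C[C@@H]3CO[Si](c4ccccc4)(c4ccccc4)C(C)(C)C | intermediate
31 | (4R,5R,6S,7R,8R,10S)-8-angeloyloxy-5,10-epoxy-15-hydroxy-1-oxogermacra-2(Z),11(13)-dien-12,6-olide (CNP0274187.1) | C=C1C(=O)O[C@@H]2[C@@H]3O[C@@](C)(C[C@@H](OC(=O)/C(C)=C\C)[C@@H]12)C(=O)C=C[C@@H]3CO | target

**Totals**
Total step count: 22.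
Longest linear sequence: 14 steps (steps 1–6, 8, 9, 17–22). The fragment E branch (steps 10–16) and the iodoacrylate branch (step 7) run in parallel.

**Three steps most likely to fail, with fallbacks**

Step 19 (ring-closing metathesis to the inside–outside bicycle). The two vinyl groups sit trans across the oxepane, so ring A closes only at the cost of considerable strain and oligomers may win. The fallback reverses the order of ring formation and sets out from 24. Ring-closing metathesis of its two vinyl groups at high dilution gives the ten-membered (2Z)-carbocycle that still carries the C1–C10 epoxide and the C5 TES ether, the macrocyclic epoxide F3, in which O5 and C10 face each other across the ring. CSA in wet CH2Cl2 then removes the TES group and transannular epoxide opening at C10 (inversion) builds rings A and B in one event, which comes back to the route at 27.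

Step 18 (acid-triggered epoxide-opening etherification). The free C8 hydroxyl of 24 can attack the allylic epoxide carbon C1 (5-endo, tetrahydrofuran formation), or the vinyl epoxide can rearrange, before O5 reaches C10. The fallback masks the competing nucleophile and sets out from 24. Silylation (TBSOTf, 2,6-lutidine) gives the C8 tert-butyldimethylsilyl ether F1, and the same acid treatment then gives the C8-silylated oxepane F2. Selective cleavage of the secondary TBS ether in the presence of the primary TBDPS ether (HF·pyridine, pyridine, 0 °C) comes back to the route at 26.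

Step 21 (Mitsunobu inversion at C8 on the rigid bicycle). The carbinol is flanked by the lactone ring and lies 1,3 to the C10 methyl group, so elimination or no reaction is likely, and the lactone carbonyl may take part. The fallback inverts C8 on the flexible open chain and puts the ester on with retention; it sets out from 24. Mitsunobu reaction with formic acid gives the inverted 8R formate F4, and KHCO3 in methanol frees the 8R alcohol F5. F5 is taken through the conditions of steps 18, 19 and 20 to the 8R oxepane diol F6, the 8R tricyclic diol F7 and the 8R enone alcohol F8. Acylation of F8 with the mixed anhydride of 29 and 2,4,6-trichlorobenzoyl chloride (Et3N, toluene, no DMAP, to avoid isomerisation to the tiglate) comes back to the route at 30.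

**Further compounds**
F1 | step 18 | C8 tert-butyldimethylsilyl ether of 24 | C=C1C(=O)O[C@H]([C@H](O[Si](CC)(CC)CC)[C@@H](CO[Si](c2ccccc2)(c2ccccc2)C(C)(C)C)C=C)[C@H]1[C@@H](O[Si](C)(C)C(C)(C)C)C[C@@]1(C)O[C@@H]1C=C
F2 | step 18 | C8 tert-butyldimethylsilyl ether of 26 | C=C1C(=O)O[C@@H]2[C@H](O[C@@](C)(C[C@H](O[Si](C)(C)C(C)(C)C)[C@@H]12)[C@H](O)C=C)[C@@H](CO[Si](c3ccccc3)(c3ccccc3)C(C)(C)C)C=C
F3 | step 19 | ten-membered (2Z)-carbocycle from 24 with C1–C10 epoxide, C5 TES ether, 8S-OH and 15-OTBDPS | C=C1C(=O)O[C@@H]2[C@H](O[Si](CC)(CC)CC)[C@@H](CO[Si](c4ccccc4)(c4ccccc4)C(C)(C)C)/C=C\[C@H]3O[C@]3(C)C[C@H](O)[C@@H]12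
F4 | step 21 | 8R formate obtained from 24 with inversion at C8 | C=C1C(=O)O[C@H]([C@H](O[Si](CC)(CC)CC)[C@@H](CO[Si](c2ccccc2)(c2ccccc2)C(C)(C)C)C=C)[C@H]1[C@H](OC=O)C[C@@]1(C)O[C@@H]1C=C
F5 | step 21 | 8R alcohol, C8 epimer of 24 | C=C1C(=O)O[C@H]([C@H](O[Si](CC)(CC)CC)[C@@H](CO[Si](c2ccccc2)(c2ccccc2)C(C)(C)C)C=C)[C@H]1[C@H](O)C[C@@]1(C)O[C@@H]1C=C
F6 | step 21 | 8R oxepane diol, C8 epimer of 26 | C=C1C(=O)O[C@@H]2[C@H](O[C@@](C)(C[C@@H](O)[C@@H]12)[C@H](O)C=C)[C@@H](CO[Si](c3ccccc3)(c3ccccc3)C(C)(C)C)C=C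
F7 | step 21 | 8R tricyclic diol, C8 epimer of 27 | C=C1C(=O)O[C@@H]2[C@@H]3O[C@@](C)(C[C@@H](O)[C@@H]12)[C@H](O)C=C[C@@H]3CO[Si](c4ccccc4)(c4ccccc4)C(C)(C)C
F8 | step 21 | 8R enone alcohol, C8 epimer of 28 | C=C1C(=O)O[C@@H]2[C@@H]3O[C@@](C)(C[C@@H](O)[C@@H]12)C(=O)C=C[C@@H]3CO[Si](c4ccccc4)(c4ccccc4)C(C)(C)C
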